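Remark on the chemistry: "prenyl" means 3-methylbut-2-en-1-yl and "MOM" means methoxymethyl; flavone numbering (O1, C2, C3, C4, C4a, C5–C8, C8a, primed positions for ring B) is used for all intermediates, also before ring C exists.

## Analysis of the target

The target is a 2-arylchromen-4-one in which benzo ring A (C4a, C5–C8, C8a) is fused to pyranone ring C (O1, C2, C3, C4) and aryl ring B sits on C2. Ring C carries a methoxy group on C3, ring A has free hydroxyls on C5 and C7 and a prenyl group on C8, and ring B has a 3',4'-catechol with a prenyl group on C5'. There is no stereocentre, and both alkenes end in two identical methyl groups, so the whole problem is one of regiochemistry and chemoselectivity. Each prenyl group lies ortho to a free phenol (C8 next to 7-OH, C5' next to 4'-OH), so strong acid can close chromans, while the alkenes rule out hydrogenolysis and late electrophilic oxidants or halogens and the free catechol is sensitive to base and air. Three things make the synthesis hard: placing the prenyl group at C8 rather than C6 of a phloroglucinol-derived ring, methylating only the C3 oxygen out of five, and putting a prenyl group next to the catechol of ring B. The strategy rests on C4, a single carbonyl carbon between C4a of ring A and the C3=C2–aryl unit, which can therefore come from carbon monoxide inserted between an ortho-iodophenol (supplying ring A, C4a, C8a and O1) and a terminal arylacetylene (supplying C3, C2 and ring B). C3 then arrives as the only sp2 C–H next to the carbonyl and can be oxygenated afterwards.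

## Retrosynthetic reasoning

The four phenolic hydroxyls of target 23 are masked as MOM ethers in 22, so the last disconnection is four O–CH2OMe bonds. These acetals survive base, organolithium reagents, palladium, carbon monoxide and hot amine. They are removed by mild acid solvolysis, without hydrogenolysis (which would reduce the prenyl groups) and without Lewis acids strong enough to cleave the C3 methyl ether.

The O–CH3 bond of 22 and then the C3–O bond of flavonol 21 are cut next, leading back to the C3-unsubstituted flavone 18. The oxygen is introduced late because the ring-forming step delivers C3 as a C–H. That hydrogen is the most acidic one in 18, so deprotonation to 19, capture on boron as 20 and oxygen transfer place the hydroxyl only there. Methylation needs no selectivity, because 21 has one free hydroxyl.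

Ring C of 18 is opened at C4a–C4, C4–C3 and O1–C2, giving iodophenol 8, carbon monoxide 15 and arylacetylene 14. This cut divides the molecule into two arenes of similar size, each with one prenyl group and two protected oxygens, and uses a one-carbon unit that costs nothing. In the forward direction palladium must join the three components to ynone 16, and the secondary amine solvent must steer ring closure through enaminone 17 to the six-membered pyranone. The 8-prenyl regiochemistry is written into 8, where the free hydroxyl sits between the iodine and the prenyl group.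

The ring-to-prenyl bond of 8 is cut by a retro-Claisen step to the 1,1-dimethylallyl ether 7. Ether 7 comes from propargyl ether 6 by semi-hydrogenation, and 6 comes from iodophenol 3 and methyl carbonate 5, an isolable propargylic electrophile made once from alcohol 4 and shared by both arenes. Iodination precedes installation of the allyl unit, so the electrophilic halogenating agent never meets an alkene and the rearrangement has only one free ortho position to go to. Compound 3 comes from bis-MOM ether 2, whose two ortho positions are equivalent by symmetry, and 2 comes from phloroglucinol 1.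

The alkyne of 14 is traced to aldehyde 13 by a one-carbon homologation. Compound 13 is the bis-MOM ether of catechol 12. The prenyl group of 12 is again removed by a retro-Claisen step to ether 11, then to 10, and finally to 3,4-dihydroxybenzaldehyde 9 and carbonate 5. The ether has to be on O4, the more acidic hydroxyl of 9, because the only free position ortho to it is C5.

## Alternatives that were turned down

Alternative 1: Ring A is disconnected at C4a–C5 and built last on a finished 2-aryl-3-methoxypyran-4-one.
- Key step: heating the acyl Meldrum's acid A1 would unmask the acylketene A2. Its enol form is a dienylketene that can close onto the pyranone C–H (the future C4a) in a six-electron cyclisation and tautomerise to the resorcinol A3.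
- For: the methoxy group is on C3 from the start, the prenyl group is fixed on C8 by the side chain, the 5,7-diol appears unprotected, and only two MOM groups remain. On the C3 oxygen and on ring A regiochemistry this plan is stronger than the chosen one. It needs no organolithium step and no selective iodination of a phloroglucinol ether.
- Against: A1 is a 2,3,6-trisubstituted pyranone with a prenylated keto side chain, and it must be built linearly with ring B attached throughout. A2 is a very electrophilic species that can dimerise or be trapped before it finds the weakly nucleophilic pyranone carbon. Ring closure of an acylketene onto a pyranone C–H has little analogy.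
- Comparison: the chosen route gives convergence instead. Each arene is reached in five steps from its own starting material, and the risk sits in a three-component step with close precedent. The price is three steps after the coupling.

Alternative 2: Ring A is assembled on a pyranone of the kojic acid (A4) type by cutting C8–C8a, C7–C8, C5–C6 and C4a–C5.
- Key step: irradiation of diazo ketone A5 with (triisopropylsilyloxy)ethyne A6 and subsequent heating would run a Wolff rearrangement, a ketene–alkyne [2+2] addition, a four-electron ring opening and a six-electron ring closure to give A7.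
- For: four bonds and a fully substituted ring A form in one operation with defined regiochemistry, the 5-OH and 7-O-silyl groups come out differentiated, and the C3 methoxy group is inherited from A4. On regiocontrol of ring A it is at least as good as the chosen plan.
- Against: A5 has a CH2 group next to the diazo carbon, so a 1,2-hydrogen shift to an enone competes with the Wolff rearrangement. The prenyl alkene can be cyclopropanated. The 4-pyranone is itself photoactive. A6 is moisture-sensitive and must be prepared. The aryl group has to be put on the pyranone first, and ring B is carried through a long linear sequence with a silyl removal added at the end.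
- Comparison: the chosen route uses no photochemistry and no diazo ketone on the main line, and its fragments are simple benzene derivatives.

Alternative 3: Ring C is cut at O1–C8a.
- Key step: the 1-(2-bromoaryl)-2-methoxy-1,3-dione A8 would be cyclised with CuI, 1,10-phenanthroline and Cs2CO3. The enolate oxygen on the ring B side displaces bromide to give A9, which is the same compound as 22.
- For: the methoxy group is on the central carbon before ring closure, so the strong-base C3 oxygenation is avoided and A9 is one step from the target. No CO pressure is needed. On these two points it is stronger than the chosen plan.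
- Against: ring A must be made as a hexasubstituted bromoarene with bromine next to the prenyl group and an acyl group on the other side. That is harder to make regioselectively than iodophenol 8, where the phenol oxygen is already in place. The dione needs C-acylation with a di-ortho-substituted aroyl unit, where O-acylation and steric hindrance interfere. The copper step must substitute a C–Br bond flanked by two substituents.
- Comparison: the chosen route offers a simpler ring A partner and joins the fragments without any prior C–C bond between them. It accepts two extra steps after the coupling.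

Key step: step 12

## Route

Step 1
Reactants: 1 phloroglucinol
Product: 2 3,5-bis(methoxymethoxy)phenol
Conditions: MOMCl (2.0 equiv), i-Pr2NEt, DMF, 0 °C to rt; chromatography, mono-ether resubmitted
Reagents that add atoms: chloromethyl methyl ether, COCCl
Why: Base-mediated O-alkylation (Williamson-type) of a threefold symmetric triphenol; with two equivalents of MOMCl the bis-ether should be the main component of a statistical mixture, and the mono- and tris-ethers differ enough in polarity to be separated.

Step 2
Reactants: 2 3,5-bis(methoxymethoxy)phenol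
Product: 3 2-iodo-3,5-bis(methoxymethoxy)phenol
Conditions: I2 (1.0 equiv), NaHCO3, THF–H2O, 0 °C
Reagents that add atoms: iodine, II
Why: Electrophilic aromatic iodination of the phenoxide under buffered conditions that leave the MOM acetals intact; the two positions ortho to the hydroxyl are equivalent and less hindered than C4 between the two MOM ethers, so mono-iodination ortho to OH is expected to dominate with one equivalent of iodine.

Step 3
Reactants: 4 2-methylbut-3-yn-2-ol
Product: 5 2-methylbut-3-yn-2-yl methyl carbonate
Conditions: n-BuLi (1.0 equiv), THF, −78 °C; ClCO2Me (1.1 equiv), −78 °C to rt; distillation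
Reagents that add atoms: methyl chloroformate, COC(=O)Cl
Why: O-Acylation of a lithium alkoxide with a chloroformate: one equivalent of n-BuLi deprotonates only the hydroxyl, which is far more acidic than the alkyne C–H, and the tertiary alkoxide attacks methyl chloroformate. The mixed carbonate is a distillable, storable propargylic electrophile, so one batch serves both arenes.

Step 4
Reactants: 3 2-iodo-3,5-bis(methoxymethoxy)phenol; 5 2-methylbut-3-yn-2-yl methyl carbonate
Product: 6 2-iodo-1,5-bis(methoxymethoxy)-3-[(2-methylbut-3-yn-2-yl)oxy]benzene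
Conditions: 5 (1.3 equiv), DBU (1.3 equiv), CuCl2·2H2O (1 mol%), MeCN, 0 °C to rt
Reagents that add atoms: none
Why: Copper-catalysed propargylic etherification: the copper acetylide of 5 ionises with loss of methyl carbonate (which collapses to CO2 and methoxide) to a copper allenylidene, and the phenoxide of 3 attacks its tertiary carbon to give the hindered aryl 1,1-dimethylpropargyl ether. At or below room temperature, with a trace of copper and no palladium, the aryl iodide is not expected to couple with the alkyne.

Step 5
Reactants: 6 2-iodo-1,5-bis(methoxymethoxy)-3-[(2-methylbut-3-yn-2-yl)oxy]benzene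
Product: 7 2-iodo-1,5-bis(methoxymethoxy)-3-[(2-methylbut-3-en-2-yl)oxy]benzene
Conditions: H2 (1 atm), Pd/CaCO3 poisoned with Pb(OAc)2 (Lindlar catalyst), quinoline, EtOAc, rt, stopped after 1 equiv H2
Reagents that add atoms: none
Why: Lindlar semi-hydrogenation of a terminal alkyne is fast and stops at the alkene on the poisoned catalyst; the aryl C–I bond and the MOM ethers are expected to survive at 1 atm and room temperature.

Step 6
Reactants: 7 2-iodo-1,5-bis(methoxymethoxy)-3-[(2-methylbut-3-en-2-yl)oxy]benzene
Product: 8 2-iodo-3,5-bis(methoxymethoxy)-6-(3-methylbut-2-en-1-yl)phenol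
Conditions: PhNEt2, 120 °C
Reagents that add atoms: none
Why: Aromatic Claisen rearrangement ([3,3]-sigmatropic shift) of the aryl 1,1-dimethylallyl ether, accelerated by the gem-dimethyl group and the electron-rich ring; the other ortho position carries iodine, so the allyl terminus can only reach the free ortho carbon, and rearomatisation gives the linear prenyl group beside the liberated hydroxyl, while the amine solvent suppresses acid-catalysed chroman formation.

Step 7
Reactants: 9 3,4-dihydroxybenzaldehyde; 5 2-methylbut-3-yn-2-yl methyl carbonate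
Product: 10 3-hydroxy-4-[(2-methylbut-3-yn-2-yl)oxy]benzaldehyde
Conditions: 5 (1.0 equiv, added slowly), DBU (1.05 equiv), CuCl2·2H2O (1 mol%), MeCN, −5 °C to rt
Reagents that add atoms: none
Why: The same copper-catalysed propargylic etherification; the 4-OH, para to the formyl group, is the more acidic hydroxyl and is deprotonated first by DBU, so with one equivalent of 5 the monoanion should be alkylated at O4, as in other monoalkylations of this catechol.

Step 8
Reactants: 10 3-hydroxy-4-[(2-methylbut-3-yn-2-yl)oxy]benzaldehyde
Product: 11 3-hydroxy-4-[(2-methylbut-3-en-2-yl)oxy]benzaldehyde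
Conditions: H2 (1 atm), Pd/CaCO3 poisoned with Pb(OAc)2 (Lindlar catalyst), quinoline, EtOAc, rt
Reagents that add atoms: none
Why: Lindlar semi-hydrogenation of the terminal alkyne; the aromatic aldehyde is not reduced on the poisoned catalyst.

Step 9
Reactants: 11 3-hydroxy-4-[(2-methylbut-3-en-2-yl)oxy]benzaldehyde
Product: 12 3,4-dihydroxy-5-(3-methylbut-2-en-1-yl)benzaldehyde
Conditions: PhNEt2, 140 °C
Reagents that add atoms: none
Why: Aromatic Claisen rearrangement from O4 to C5, the only free position ortho to O4 because C3 carries the hydroxyl; tautomerisation restores the arene and leaves the linear prenyl group.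

Step 10
Reactants: 12 3,4-dihydroxy-5-(3-methylbut-2-en-1-yl)benzaldehyde
Product: 13 3,4-bis(methoxymethoxy)-5-(3-methylbut-2-en-1-yl)benzaldehyde
Conditions: MOMCl (3 equiv), i-Pr2NEt, DMF, 0 °C to rt
Reagents that add atoms: chloromethyl methyl ether, COCCl
Why: Exhaustive O-alkylation of both phenols (Williamson-type); no selectivity is required and the aldehyde and alkene are inert.

Step 11
Reactants: 13 3,4-bis(methoxymethoxy)-5-(3-methylbut-2-en-1-yl)benzaldehyde
Product: 14 5-ethynyl-1,2-bis(methoxymethoxy)-3-(3-methylbut-2-en-1-yl)benzene
Conditions: dimethyl (1-diazo-2-oxopropyl)phosphonate, K2CO3, MeOH, 0 °C to rt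
Reagents that add atoms: dimethyl (1-diazo-2-oxopropyl)phosphonate, CC(=O)C(=[N+]=[N-])P(=O)(OC)OC
Why: Seyferth–Gilbert homologation in the Ohira–Bestmann variant: methanolysis of the reagent releases the diazomethylphosphonate anion, which adds to the non-enolisable aldehyde in a Horner–Wadsworth–Emmons-type step, and loss of N2 with 1,2-hydrogen shift gives the terminal alkyne under mild base that leaves the MOM ethers and the prenyl group untouched.

Step 12
Reactants: 8 2-iodo-3,5-bis(methoxymethoxy)-6-(3-methylbut-2-en-1-yl)phenol; 14 5-ethynyl-1,2-bis(methoxymethoxy)-3-(3-methylbut-2-en-1-yl)benzene; 15 carbon monoxide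
Product: 18 5,7-bis(methoxymethoxy)-8-(3-methylbut-2-en-1-yl)-2-[3,4-bis(methoxymethoxy)-5-(3-methylbut-2-en-1-yl)phenyl]-4H-chromen-4-one, via ortho-hydroxyaryl ynone 16 (not isolated), via diethylamino enaminone 17 (not isolated)
Conditions: 14 (1.3 equiv), PdCl2(PPh3)2 (5 mol%), CO (20 bar), Et2NH, 120 °C, autoclave
Reagents that add atoms: none
Why: This is a carbonylative Sonogashira coupling followed by amine-mediated cyclisation, the reaction type known for 2-iodophenols, terminal alkynes and CO in a secondary amine. The divalent palladium precatalyst is reduced in situ to zerovalent palladium, which inserts into the C–I bond of 8; CO then inserts to give an aroylpalladium iodide, and amine-assisted alkynyl transfer from 14 with reductive elimination forms C4a–C4 and C4–C3 in ynone 16. Diethylamine adds to C2 of the ynone to give enaminone 17, whose phenol oxygen attacks the amino-bearing C2 and expels the amine, forming O1–C2. Ring C thus closes by an addition–elimination that is 6-endo-trig with respect to the C2=C3 bond of 17 (6-exo-trig if counted on its iminium resonance form) and amounts overall to a 6-endo-dig closure of 16; no stereocentre is formed. Carbonylative coupling must win over direct coupling, which the CO pressure, the absence of copper and the hindered, electron-rich arylpalladium should secure. The flavone must win over the aurone, which the amine should secure by converting 16 into 17 before the phenoxide can close in the 5-exo-dig sense at C3. The 8-prenyl regiochemistry is fixed because the only free hydroxyl of 8 lies between the iodine and the prenyl group. The trisubstituted alkenes and the MOM acetals should be inert to the palladium, CO and amine.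

Step 13
Reactants: 18 5,7-bis(methoxymethoxy)-8-(3-methylbut-2-en-1-yl)-2-[3,4-bis(methoxymethoxy)-5-(3-methylbut-2-en-1-yl)phenyl]-4H-chromen-4-one
Product: 21 3-hydroxy-5,7-bis(methoxymethoxy)-8-(3-methylbut-2-en-1-yl)-2-[3,4-bis(methoxymethoxy)-5-(3-methylbut-2-en-1-yl)phenyl]-4H-chromen-4-one, via 3-lithioflavone 19 (not isolated), via dimethyl flavon-3-ylboronate 20 (not isolated)
Conditions: LDA (1.5 equiv), THF, −78 °C; B(OMe)3 (3 equiv), −78 to 0 °C; AcOH (1.5 equiv), then Me3NO (3 equiv), 0 °C to rt; aq. work-up
Reagents that add atoms: trimethylamine N-oxide, C[N+](C)(C)[O-]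
Why: Deprotonation of the flavone at C3 (the only sp2 C–H next to the carbonyl, helped by lithium coordination to the C4 oxygen), trapping on boron and oxidation with 1,2-migration of C3 from boron to oxygen is the known lithiation–borylation–oxidation route from flavones to flavonols; the amine N-oxide transfers oxygen only to boron, so the two alkenes are not epoxidised as they would be by peracids.

Step 14
Reactants: 21 3-hydroxy-5,7-bis(methoxymethoxy)-8-(3-methylbut-2-en-1-yl)-2-[3,4-bis(methoxymethoxy)-5-(3-methylbut-2-en-1-yl)phenyl]-4H-chromen-4-one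
Product: 22 3-methoxy-5,7-bis(methoxymethoxy)-8-(3-methylbut-2-en-1-yl)-2-[3,4-bis(methoxymethoxy)-5-(3-methylbut-2-en-1-yl)phenyl]-4H-chromen-4-one
Conditions: MeI, K2CO3, acetone, 50 °C
Reagents that add atoms: iodomethane, CI
Why: Williamson O-methylation; 21 has a single free hydroxyl, so no selectivity is needed.

Step 15
Reactants: 22 3-methoxy-5,7-bis(methoxymethoxy)-8-(3-methylbut-2-en-1-yl)-2-[3,4-bis(methoxymethoxy)-5-(3-methylbut-2-en-1-yl)phenyl]-4H-chromen-4-one
Product: 23 5,7-dihydroxy-2-[3,4-dihydroxy-5-(3-methylbut-2-en-1-yl)phenyl]-3-methoxy-8-(3-methylbut-2-en-1-yl)-4H-chromen-4-one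
Conditions: HCl (3 M aq)/MeOH, 50 °C, under N2
Reagents that add atoms: none
Why: Acid-catalysed acetal solvolysis (transacetalisation to methanol) removes the four MOM groups while the methyl ether on C3 is inert; moderate acid strength and temperature are chosen to stay below the threshold for cyclisation of the prenyl groups onto the neighbouring phenols.

## Compound list

1 | phloroglucinol (benzene-1,3,5-triol) | Oc1cc(O)cc(O)c1 | starting material
2 | 3,5-bis(methoxymethoxy)phenol | COCOc1cc(O)cc(OCOC)c1 | intermediate
3 | 2-iodo-3,5-bis(methoxymethoxy)phenol | Oc1cc(OCOC)cc(OCOC)c1I | intermediate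
4 | 2-methylbut-3-yn-2-ol | CC(C)(O)C#C | starting material
5 | 2-methylbut-3-yn-2-yl methyl carbonate | COC(=O)OC(C)(C)C#C | intermediate
6 | 2-iodo-1,5-bis(methoxymethoxy)-3-[(2-methylbut-3-yn-2-yl)oxy]benzene | C#CC(C)(C)Oc1cc(OCOC)cc(OCOC)c1I | intermediate
7 | 2-iodo-1,5-bis(methoxymethoxy)-3-[(2-methylbut-3-en-2-yl)oxy]benzene | C=CC(C)(C)Oc1cc(OCOC)cc(OCOC)c1I | intermediate
8 | 2-iodo-3,5-bis(methoxymethoxy)-6-(3-methylbut-2-en-1-yl)phenol | Oc1c(I)c(OCOC)cc(OCOC)c1CC=C(C)C | intermediate
9 | 3,4-dihydroxybenzaldehyde | O=Cc1ccc(O)c(O)c1 | starting material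
10 | 3-hydroxy-4-[(2-methylbut-3-yn-2-yl)oxy]benzaldehyde | O=Cc1ccc(OC(C)(C)C#C)c(O)c1 | intermediate
11 | 3-hydroxy-4-[(2-methylbut-3-en-2-yl)oxy]benzaldehyde | O=Cc1ccc(OC(C)(C)C=C)c(O)c1 | intermediate
12 | 3,4-dihydroxy-5-(3-methylbut-2-en-1-yl)benzaldehyde | O=Cc1cc(O)c(O)c(CC=C(C)C)c1 | intermediate
13 | 3,4-bis(methoxymethoxy)-5-(3-methylbut-2-en-1-yl)benzaldehyde | O=Cc1cc(OCOC)c(OCOC)c(CC=C(C)C)c1 | intermediate
14 | 5-ethynyl-1,2-bis(methoxymethoxy)-3-(3-methylbut-2-en-1-yl)benzene | C#Cc1cc(OCOC)c(OCOC)c(CC=C(C)C)c1 | intermediate
15 | carbon monoxide | [C-]#[O+] | starting material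
16 | 1-[2-hydroxy-4,6-bis(methoxymethoxy)-3-(3-methylbut-2-en-1-yl)phenyl]-3-[3,4-bis(methoxymethoxy)-5-(3-methylbut-2-en-1-yl)phenyl]prop-2-yn-1-one | O=C(C#Cc1cc(OCOC)c(OCOC)c(CC=C(C)C)c1)c1c(O)c(CC=C(C)C)c(OCOC)cc1OCOC | intermediate (not isolated)
17 | 3-(diethylamino)-1-[2-hydroxy-4,6-bis(methoxymethoxy)-3-(3-methylbut-2-en-1-yl)phenyl]-3-[3,4-bis(methoxymethoxy)-5-(3-methylbut-2-en-1-yl)phenyl]prop-2-en-1-one (alkene geometry not defined, both isomers converge) | CCN(CC)C(=CC(=O)c1c(O)c(CC=C(C)C)c(OCOC)cc1OCOC)c1cc(OCOC)c(OCOC)c(CC=C(C)C)c1 | intermediate (not isolated)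
18 | 5,7-bis(methoxymethoxy)-8-(3-methylbut-2-en-1-yl)-2-[3,4-bis(methoxymethoxy)-5-(3-methylbut-2-en-1-yl)phenyl]-4H-chromen-4-one | O=c1cc(-c2cc(OCOC)c(OCOC)c(CC=C(C)C)c2)oc2c(CC=C(C)C)c(OCOC)cc(OCOC)c12 | intermediate
19 | 3-lithio derivative of 18 | [Li]c1c(-c2cc(OCOC)c(OCOC)c(CC=C(C)C)c2)oc2c(CC=C(C)C)c(OCOC)cc(OCOC)c2c1=O | intermediate (not isolated)
20 | dimethyl {5,7-bis(methoxymethoxy)-8-(3-methylbut-2-en-1-yl)-2-[3,4-bis(methoxymethoxy)-5-(3-methylbut-2-en-1-yl)phenyl]-4-oxo-4H-chromen-3-yl}boronate | COB(OC)c1c(-c2cc(OCOC)c(OCOC)c(CC=C(C)C)c2)oc2c(CC=C(C)C)c(OCOC)cc(OCOC)c2c1=O | intermediate (not isolated)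
21 | 3-hydroxy-5,7-bis(methoxymethoxy)-8-(3-methylbut-2-en-1-yl)-2-[3,4-bis(methoxymethoxy)-5-(3-methylbut-2-en-1-yl)phenyl]-4H-chromen-4-one | Oc1c(-c2cc(OCOC)c(OCOC)c(CC=C(C)C)c2)oc2c(CC=C(C)C)c(OCOC)cc(OCOC)c2c1=O | intermediate
22 | 3-methoxy-5,7-bis(methoxymethoxy)-8-(3-methylbut-2-en-1-yl)-2-[3,4-bis(methoxymethoxy)-5-(3-methylbut-2-en-1-yl)phenyl]-4H-chromen-4-one | COc1c(-c2cc(OCOC)c(OCOC)c(CC=C(C)C)c2)oc2c(CC=C(C)C)c(OCOC)cc(OCOC)c2c1=O | intermediate
23 | 5,7-dihydroxy-2-[3,4-dihydroxy-5-(3-methylbut-2-en-1-yl)phenyl]-3-methoxy-8-(3-methylbut-2-en-1-yl)-4H-chromen-4-one (5,7,3',4'-tetrahydroxy-3-methoxy-8,5'-diprenylflavone) | COc1c(-c2cc(O)c(O)c(CC=C(C)C)c2)oc2c(CC=C(C)C)c(O)cc(O)c2c1=O | target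

## Step count and uncertain steps

Total: 15 steps. Longest linear sequence: 10 steps (step 3, steps 7–11 and steps 12–15, counted from alcohol 4). Counted from the arene starting materials 1 and 9, each branch is 9 steps long (steps 1, 2, 4–6 and 12–15; steps 7–11 and 12–15).

Step 12 (key step).
- What may go wrong: CO insertion may be too slow, so that direct alkynylation and cyclisation to a benzofuran intervene. The aroylpalladium species may be captured by diethylamine (aminocarbonylation). Oxidative addition into the di-ortho-substituted, electron-rich C–I bond may be sluggish, with catalyst precipitation under CO. Premature five-membered closure of the ynone is also possible.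
- Fallback: it sets out from 8 and 14 and comes back at 18, assembling the same three bonds without palladium. Alkyne 14 is lithiated (n-BuLi, THF, −78 °C) and formylated with DMF to 3-[3,4-bis(methoxymethoxy)-5-(3-methylbut-2-en-1-yl)phenyl]prop-2-ynal F1. Iodophenol 8 is treated with n-BuLi (2.1 equiv, THF, −78 °C; O–H deprotonation, then iodine–lithium exchange) and added to F1 to give the racemic propargylic alcohol 1-[2-hydroxy-4,6-bis(methoxymethoxy)-3-(3-methylbut-2-en-1-yl)phenyl]-3-[3,4-bis(methoxymethoxy)-5-(3-methylbut-2-en-1-yl)phenyl]prop-2-yn-1-ol F2. Oxidation with MnO2 in CH2Cl2 gives ynone 16, now isolated, and Et2NH in EtOH at rt closes it through 17 to 18.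

Step 13.
- What may go wrong: the 3-lithio species 19 may ring-open by β-elimination of the phenoxide, which reverts to the phenoxide of 16. Lithiation ortho to MOM ethers may compete. The α-boryl enone 20 may lose boron by protonation before oxygen transfer. Material that ring-opens is not lost, since 16 closes again to 18 with Et2NH.
- Fallback: it sets out from 18 and comes back at 22, bypassing 21. The anion generated with LDA at −78 °C is quenched at once with I2 to the isolable 3-iodo-5,7-bis(methoxymethoxy)-8-(3-methylbut-2-en-1-yl)-2-[3,4-bis(methoxymethoxy)-5-(3-methylbut-2-en-1-yl)phenyl]-4H-chromen-4-one F3. The methoxy group is then introduced directly by copper-catalysed C–O coupling (CuI, 3,4,7,8-tetramethyl-1,10-phenanthroline, Cs2CO3, MeOH/toluene, 90 °C). This fallback removes the borylation and oxidation stage but still depends on the C3 deprotonation.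

Step 2.
- What may go wrong: iodination may occur at C4 between the two MOM ethers, or twice, since all three ring positions are activated.
- Fallback: it sets out from 2 and comes back at 3, using directed ortho-metalation. Compound 2 is carbamoylated (ClCONEt2, K2CO3, MeCN, reflux) to 3,5-bis(methoxymethoxy)phenyl N,N-diethylcarbamate F4. Lithiation with s-BuLi/TMEDA (THF, −78 °C) should take place between the carbamate, the strongest directing group, and a MOM ether. Quenching with I2 at −78 °C, before any anionic Fries rearrangement, gives 2-iodo-3,5-bis(methoxymethoxy)phenyl N,N-diethylcarbamate F5. Hydrolysis with NaOH in EtOH at reflux releases 3.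

Step 7.
- What may go wrong: the leaving group of 5 returns the base, so late in the reaction the 3-OH of the product can be deprotonated and alkylation may occur at O3 or at both oxygens. The catechol may also sequester the copper catalyst.
- Fallback: it sets out from 9 and comes back at 13, using the opposite regiochemistry of the catechol dianion. Compound 9 is converted into its dianion (NaH, 2.2 equiv, DMSO) and treated with MOMCl (1.0 equiv). The 3-oxide is not conjugated with the formyl group and is the more nucleophilic site, so this should give 4-hydroxy-3-(methoxymethoxy)benzaldehyde F6. F6 has one free hydroxyl and is taken through the same sequence: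
  - propargylation with 5 (DBU, CuCl2·2H2O, MeCN) to 3-(methoxymethoxy)-4-[(2-methylbut-3-yn-2-yl)oxy]benzaldehyde F7;
  - Lindlar reduction to 3-(methoxymethoxy)-4-[(2-methylbut-3-en-2-yl)oxy]benzaldehyde F8;
  - Claisen rearrangement to 4-hydroxy-3-(methoxymethoxy)-5-(3-methylbut-2-en-1-yl)benzaldehyde F9;
  - MOM protection to 13.

Step 15.
- What may go wrong: acid may cyclise the prenyl groups onto the adjacent free phenols (7-OH with the C8 prenyl, 4'-OH with the C5' prenyl) to chromans, or add solvent to the alkenes, before the last MOM group is gone.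
- Fallback: it sets out from 22 and comes back at 23, avoiding Brønsted acid. Treatment with Me3SiOTf and 2,2'-bipyridyl (CH2Cl2, 0 °C) exchanges the aryl MOM ethers for silyl ethers under buffered conditions, giving 3-methoxy-5,7-bis(trimethylsilyloxy)-8-(3-methylbut-2-en-1-yl)-2-[3,4-bis(trimethylsilyloxy)-5-(3-methylbut-2-en-1-yl)phenyl]-4H-chromen-4-one F10. Water at rt then hydrolyses F10 to 23.

## Further compounds

F1 | step 12 | 3-[3,4-bis(methoxymethoxy)-5-(3-methylbut-2-en-1-yl)phenyl]prop-2-ynal | O=CC#Cc1cc(OCOC)c(OCOC)c(CC=C(C)C)c1
F2 | step 12 | 1-[2-hydroxy-4,6-bis(methoxymethoxy)-3-(3-methylbut-2-en-1-yl)phenyl]-3-[3,4-bis(methoxymethoxy)-5-(3-methylbut-2-en-1-yl)phenyl]prop-2-yn-1-ol (racemic) | OC(C#Cc1cc(OCOC)c(OCOC)c(CC=C(C)C)c1)c1c(O)c(CC=C(C)C)c(OCOC)cc1OCOC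
F3 | step 13 | 3-iodo-5,7-bis(methoxymethoxy)-8-(3-methylbut-2-en-1-yl)-2-[3,4-bis(methoxymethoxy)-5-(3-methylbut-2-en-1-yl)phenyl]-4H-chromen-4-one | O=c1c(I)c(-c2cc(OCOC)c(OCOC)c(CC=C(C)C)c2)oc2c(CC=C(C)C)c(OCOC)cc(OCOC)c12
F4 | step 2 | 3,5-bis(methoxymethoxy)phenyl N,N-diethylcarbamate | CCN(CC)C(=O)Oc1cc(OCOC)cc(OCOC)c1
F5 | step 2 | 2-iodo-3,5-bis(methoxymethoxy)phenyl N,N-diethylcarbamate | CCN(CC)C(=O)Oc1cc(OCOC)cc(OCOC)c1I
F6 | step 7 | 4-hydroxy-3-(methoxymethoxy)benzaldehyde | O=Cc1ccc(O)c(OCOC)c1
F7 | step 7 | 3-(methoxymethoxy)-4-[(2-methylbut-3-yn-2-yl)oxy]benzaldehyde | O=Cc1ccc(OC(C)(C)C#C)c(OCOC)c1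
F8 | step 7 | 3-(methoxymethoxy)-4-[(2-methylbut-3-en-2-yl)oxy]benzaldehyde | O=Cc1ccc(OC(C)(C)C=C)c(OCOC)c1
F9 | step 7 | 4-hydroxy-3-(methoxymethoxy)-5-(3-methylbut-2-en-1-yl)benzaldehyde | O=Cc1cc(OCOC)c(O)c(CC=C(C)C)c1
F10 | step 15 | 3-methoxy-5,7-bis(trimethylsilyloxy)-8-(3-methylbut-2-en-1-yl)-2-[3,4-bis(trimethylsilyloxy)-5-(3-methylbut-2-en-1-yl)phenyl]-4H-chromen-4-one | COc1c(-c2cc(O[Si](C)(C)C)c(O[Si](C)(C)C)c(CC=C(C)C)c2)oc2c(CC=C(C)C)c(O[Si](C)(C)C)cc(O[Si](C)(C)C)c2c1=O
A1 | alternative 1 | 5-(1-hydroxy-2-{5-methoxy-4-oxo-6-[3,4-bis(methoxymethoxy)-5-(3-methylbut-2-en-1-yl)phenyl]-4H-pyran-2-yl}-5-methylhex-4-en-1-ylidene)-2,2-dimethyl-1,3-dioxane-4,6-dione (racemic) | COc1c(-c2cc(OCOC)c(OCOC)c(CC=C(C)C)c2)oc(C(CC=C(C)C)C(O)=C2C(=O)OC(C)(C)OC2=O)cc1=O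
A2 | alternative 1 | 4-{5-methoxy-4-oxo-6-[3,4-bis(methoxymethoxy)-5-(3-methylbut-2-en-1-yl)phenyl]-4H-pyran-2-yl}-7-methylocta-1,6-diene-1,3-dione (acylketene, racemic) | COc1c(-c2cc(OCOC)c(OCOC)c(CC=C(C)C)c2)oc(C(CC=C(C)C)C(=O)C=C=O)cc1=O
A3 | alternative 1 | 5,7-dihydroxy-3-methoxy-8-(3-methylbut-2-en-1-yl)-2-[3,4-bis(methoxymethoxy)-5-(3-methylbut-2-en-1-yl)phenyl]-4H-chromen-4-one | COc1c(-c2cc(OCOC)c(OCOC)c(CC=C(C)C)c2)oc2c(CC=C(C)C)c(O)cc(O)c2c1=O
A4 | alternative 2 | kojic acid (5-hydroxy-2-(hydroxymethyl)-4H-pyran-4-one) | OCc1cc(=O)c(O)co1
A5 | alternative 2 | 2-diazo-1-{5-methoxy-4-oxo-6-[3,4-bis(methoxymethoxy)-5-(3-methylbut-2-en-1-yl)phenyl]-4H-pyran-2-yl}-5-methylhex-4-en-1-one | COc1c(-c2cc(OCOC)c(OCOC)c(CC=C(C)C)c2)oc(C(=O)C(=[N+]=[N-])CC=C(C)C)cc1=O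
A6 | alternative 2 | (triisopropylsilyloxy)ethyne | C#CO[Si](C(C)C)(C(C)C)C(C)C
A7 | alternative 2 | 5-hydroxy-3-methoxy-8-(3-methylbut-2-en-1-yl)-7-(triisopropylsilyloxy)-2-[3,4-bis(methoxymethoxy)-5-(3-methylbut-2-en-1-yl)phenyl]-4H-chromen-4-one | COc1c(-c2cc(OCOC)c(OCOC)c(CC=C(C)C)c2)oc2c(CC=C(C)C)c(O[Si](C(C)C)(C(C)C)C(C)C)cc(O)c2c1=O
A8 | alternative 3 | 1-[2-bromo-4,6-bis(methoxymethoxy)-3-(3-methylbut-2-en-1-yl)phenyl]-2-methoxy-3-[3,4-bis(methoxymethoxy)-5-(3-methylbut-2-en-1-yl)phenyl]propane-1,3-dione (racemic) | COC(C(=O)c1cc(OCOC)c(OCOC)c(CC=C(C)C)c1)C(=O)c1c(Br)c(CC=C(C)C)c(OCOC)cc1OCOC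
A9 | alternative 3 | 3-methoxy-5,7-bis(methoxymethoxy)-8-(3-methylbut-2-en-1-yl)-2-[3,4-bis(methoxymethoxy)-5-(3-methylbut-2-en-1-yl)phenyl]-4H-chromen-4-one (identical with 22) | COc1c(-c2cc(OCOC)c(OCOC)c(CC=C(C)C)c2)oc2c(CC=C(C)C)c(OCOC)cc(OCOC)c2c1=O
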